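(The readings are calculated on assumed constants; the scatter is artificial.)

The constant I needed first was the second-order constant of electrophile with nucleophile, and I read it early, while little target stood in the flask.

in all of them: electrophile 0.20 M; gas 72 mM (held)
- Thursday's: nucleophile 0.25 M (fed, over 15 h); run made earlier
- Friday's: nucleophile 0.58 M (fed, over 15 h); run made earlier
- blue: nucleophile 0.190 M (fed, over 15 h); time 30 h
- green: nucleophile 0.380 M (fed, over 15 h); time 30 h

| run | time / h | electrophile / % | target / % |
|---|---|---|---|
| Thursday's | 2.00 | 98 | 2 |
| Thursday's | 5.00 | 94 | 7 |
| Thursday's | 10.0 | 84 | 22 |
| Thursday's | 15.0 | 65 | 37 |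
| Friday's | 1.33 | 99 | 0 |
| Friday's | 3.00 | 94 | 7 |
| Friday's | 6.00 | 80 | 16 |
| Friday's | 15.0 | 39 | 66 |

(standard deviation of a reading: 2 percentage points)

- at the start none of the gas is in solution

- part of the electrophile that has reacted at the end, blue
- part of the electrophile that has reacted at the end, green
- what raising the concentration of nucleophile from its lowest to its highest value here does to the part of the electrophile that has reacted (changes below 5 percentage points count as none) (it rises / no change / it falls)

At 3.00 h in Friday's run the target read 7%, with 0.0580 M of nucleophile fed on average up to then. That gives a constant of 0.402 /M/h, a rough reading because the scatter is 2 percentage points.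

The bench rule counts one nucleophile per electrophile, which makes blue, at 0.950 equivalents, nearly balanced. Between 6.00 h and 15.0 h of Friday's run, however, the rule left 0.324 M of nucleophile, while the rate of target formation and my constant called for 0.234 M, which is less.

Friday's interval therefore read 2.10 and Thursday's last interval 1.74, with a mean of 1.92, all of them readings that carry the scatter. This is the nucleophile cost, the nucleophile gone per target formed, and the rule's value of one is the zero of its scale. The border is the charge divided by the cost and by the electrophile: 0.495 in blue, which at that cost pays for about half of the electrophile and makes nucleophile the limiting reagent over the time asked, and 0.991 in green, which at that cost stands near balance.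

Scaling the target at the end of the feed by the charge, I took 28.1% reacted in blue and 48.4% in green. Integrating from 15 h to 30 h at that cost gave 44.4% for blue and 76.1% for green, a rise of 32 points.

The forecast, taking “nucleophile present as fed minus consumed”, gave 54% for blue (45% to 60%) and 81% for green (70% to 87%), both higher than mine, and on the trend said: it rises.

The flask gave 43.1% for blue and 74.7% for green; on the trend, it rises, by 32 points.

    gas ⇌ free base, rate k1*(csat - [free base]) (kL = 0.0392 /h)
    nucleophile + acid set free ⇌ protonated nucleophile, settled at all times (K = 1360 /M)
    electrophile + nucleophile ⇌ acid set free + target (K = 1.20, k = 0.396 /M/h)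
    acid set free + free base ⇌ salt of the base (K = 59000 /M, k = 0.589 /M/h)
    acid set free + target → side product (k = 0.390 /M/h)

In blue at 12.8 h the forward main step alone gave the electrophile a half-life of 23 h, while the forward passage to salt of the base gave the free base 120 d. At 30.0 h blue held 0.0821 M of protonated nucleophile against 6.21 × 10⁻⁴ M of salt of the base. Beside the 1.92 I had read, the charged nucleophile no longer free per electrophile reacted stood at 1.95 in blue at 30.0 h, and at 1.98 in the same flask charged with 0.12 M of electrophile, where 57.1% had reacted.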